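The plan reads ring B of the target as a latent 2,6-dimethyl-1,4-benzoquinone: C6 and C9 are its carbonyl carbons, C17 and C20 its methyl groups and C7=C8 one of its methyl-bearing edges. A chiral oxazaborolidinium cation adds 4-methylpenta-1,3-diene across the other edge, C5=C10, forming C1–C10 and C4–C5, closing ring A and fixing the quaternary C10 stereocentre in a single operation. The precursors are simply the commercial quinone 1 and diene 2; the cis ene-dione 3 that results already carries oxygen at C6, the C7=C8 alkene with C17, and a C9 carbonyl onto which the side chain is later built and joined by a B-alkyl Suzuki coupling.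

Key step: step 1

Remarks on the chemistry:
- Labdane numbering is used for positions (C1–C10 decalin, C11–C16 side chain, C17 on C8, C20 on C10). "The C20 face" is the face of ring B that carries the angular methyl.
- Assumption: the facial sense of step 1 is taken from the accepted pre-transition-state model for this catalyst class, which calls for the (S)-prolinol-derived catalyst; if the antipode of 3 formed, the (R)-catalyst would be used instead.
- The structures are consistent: adduct 3 has the C10 configuration of the target, and the (Z)-iodide 16 leads to the (E)-enoate of the target because the CIP priorities change on coupling, not the geometry.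

Step 1
Reactants: 1 2,6-dimethyl-1,4-benzoquinone; 2 4-methylpenta-1,3-diene
Product: 3 (4aS,8aR)-2,5,5,8a-tetramethyl-4a,5,8,8a-tetrahydronaphthalene-1,4-dione (cis-fused, H5 and C20 on the same face)
Conditions: (S)-1-(2-methylphenyl)-3,3-diphenyltetrahydro-1H,3H-pyrrolo[1,2-c][1,3,2]oxazaborole (20 mol %), Tf2NH (18 mol %), 2 (3 equiv, freshly distilled), CH2Cl2, −78 → −40 °C
Reagents that add atoms: none
Why: The N-protonated oxazaborolidine binds the C6 carbonyl oxygen of 1 on the lone pair syn to C5–H (the C9 carbonyl is flanked by two methyl-bearing carbons), which lowers the LUMO of the C5=C10 edge and stacks it on a catalyst phenyl group so that only one face is open to the diene. A concerted but asynchronous Diels–Alder [4+2] cycloaddition follows, the closest known reaction type being oxazaborolidinium-catalysed cycloadditions of methyl-substituted benzoquinones with acyclic dienes. Ring A is closed by this intermolecular six-electron cycloaddition, which forms C1–C10 and C4–C5 suprafacially on both partners through an endo transition state. C10 is set by the catalyst-controlled face and C5 follows from the suprafacial addition, so the two centres are delivered as the cis adduct. The regiochemistry needed (CH2 terminus to C10, CMe2 terminus to C5) is secured electronically, because the more nucleophilic unsubstituted diene terminus attacks the β-carbon C10 of the activated enone, and sterically, because the alternative would join two fully substituted carbons. No site selectivity is required, since the two methyl-bearing edges of the symmetric quinone are equivalent.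

Step 2
Reactants: 3 cis ene-dione
Product: 4 (4aR,8aR)-2,5,5,8a-tetramethyl-4a,5,8,8a-tetrahydronaphthalene-1,4-dione (trans-fused, H5 opposite C20)
Conditions: DBU (0.1 equiv), CH2Cl2, 0 °C → rt
Reagents that add atoms: none
Why: Base-catalysed epimerisation through the C5 enolate (C5–H is the only enolisable position and the quaternary C10 rules out aromatisation) should settle under thermodynamic control on the trans-fused epimer, in which C1 and C4 are both equatorial on ring B.

Step 3
Reactants: 4 trans ene-dione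
Product: 5 (4S,4aR,8aR)-4-hydroxy-2,5,5,8a-tetramethyl-4a,5,8,8a-tetrahydronaphthalen-1(4H)-one (6-OH axial, on the C20 face)
Conditions: NaBH4 (0.5 equiv), CeCl3·7H2O, MeOH, −78 °C
Reagents that add atoms: none
Why: Luche 1,2-reduction should select the C6 carbonyl (C9 is flanked by the quaternary C10 and the C8 methyl) and deliver hydride from the face opposite the syn-axial C20 and C4 methyl groups, giving the axial 6-alcohol while the cerium salt suppresses conjugate reduction.

Step 4
Reactants: 5 axial allylic alcohol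
Product: 7 (4R,4aR,8aR)-4-hydroxy-2,5,5,8a-tetramethyl-4a,5,8,8a-tetrahydronaphthalen-1(4H)-one (6-OH equatorial, opposite C20), via inverted 4-nitrobenzoate ester 6 (not isolated)
Conditions: PPh3, DIAD, 4-nitrobenzoic acid, THF, 0 °C → rt; then K2CO3 (cat.), MeOH, 0 °C
Reagents that add atoms: 4-nitrobenzoic acid, O=C(O)c1ccc(cc1)[N+](=O)[O-]
Why: Mitsunobu esterification is an SN2 displacement of the alkoxyphosphonium at the allylic, enone-activated C6 by carboxylate from the open face opposite C20, which inverts C6 to the equatorial configuration of the target, and mild methanolysis then frees the alcohol (whose oxygen comes from the acid) without disturbing the enone.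

Step 5
Reactants: 7 equatorial allylic alcohol
Product: 8 (4R,4aR,8aR)-4-[(tert-butyldimethylsilyl)oxy]-2,5,5,8a-tetramethyl-4a,5,8,8a-tetrahydronaphthalen-1(4H)-one
Conditions: TBSOTf, 2,6-lutidine, CH2Cl2, −78 → 0 °C
Reagents that add atoms: tert-butyldimethylsilyl trifluoromethanesulfonate, CC(C)(C)[Si](C)(C)OS(=O)(=O)C(F)(F)F
Why: Silyl ether formation with the reactive triflate protects the hindered secondary alcohol as a TBS ether that should tolerate ylides, boranes, aqueous carbonate and SeO2 and can be removed at the end without touching an acetate.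

Step 6
Reactants: 8 silyl ether
Product: 9 (4R,4aR,8aR)-4-[(tert-butyldimethylsilyl)oxy]-2,5,5,8a-tetramethyl-4a,5,6,7,8,8a-hexahydronaphthalen-1(4H)-one
Conditions: H2 (4 atm), RhCl(PPh3)3 (10 mol %), benzene/EtOH, rt
Reagents that add atoms: none
Why: Homogeneous hydrogenation with the rhodium chloride phosphine complex reduces the cis-disubstituted C2=C3 alkene of ring A and should leave the trisubstituted conjugated C7=C8 bond and the allylic C–O bond alone, as in the selective reduction of the isolated alkene of carvone.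

Step 7
Reactants: 9 enone
Product: 10 (4R,4aR,8aR)-4-[(tert-butyldimethylsilyl)oxy]-2,5,5,8a-tetramethyl-1-methylidene-1,4,4a,5,6,7,8,8a-octahydronaphthalene (C7=C8 and exocyclic C9=C11 diene)
Conditions: Ph3PCH3Br, KOtBu (slight deficiency), toluene, 90 °C
Reagents that add atoms: methyltriphenylphosphonium bromide, C[P+](c1ccccc1)(c1ccccc1)c1ccccc1.[Br-]
Why: Wittig methylenation at elevated temperature is established for 2,6,6-trisubstituted cyclohexenones of this kind, and here the ketone has no α-hydrogen while its only acidic hydrogen, the axial γ-H6, is shielded by the two syn-axial methyl groups.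

Step 8
Reactants: 10 diene
Product: 12 [(1R,4R,4aR,8aS)-4-[(tert-butyldimethylsilyl)oxy]-2,5,5,8a-tetramethyl-1,4,4a,5,6,7,8,8a-octahydronaphthalen-1-yl]methanol (H9 opposite C20, CH2OH equatorial), via B-alkyl-9-BBN adduct 11 (not isolated)
Conditions: 9-BBN, THF, 0 → 50 °C; then NaOH, H2O2, 0 °C → rt
Reagents that add atoms: 9-borabicyclo[3.3.1]nonane, B1C2CCCC1CCC2 (its boron is carried by 11 only); hydrogen peroxide, OO
Why: Hydroboration–oxidation with 9-BBN places boron on the terminal C11 of the 1,1-disubstituted alkene (the trisubstituted C7=C8 is inert) and delivers hydrogen to C9 from the face opposite the axial C20 methyl on the neighbouring C10, which sets C9 with the carbon substituent equatorial as in the target.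

Step 9
Reactants: 12 primary alcohol
Product: 13 (1R,4R,4aR,8aR)-4-[(tert-butyldimethylsilyl)oxy]-2,5,5,8a-tetramethyl-1,4,4a,5,6,7,8,8a-octahydronaphthalene-1-carbaldehyde
Conditions: Dess–Martin periodinane, pyridine, CH2Cl2, 0 °C
Reagents that add atoms: none
Why: Dess–Martin oxidation under pyridine-buffered conditions gives the β,γ-unsaturated aldehyde without the acid or base that would epimerise C9 or draw the C7=C8 bond into conjugation.

Step 10
Reactants: 13 aldehyde
Product: 14 (1R,4R,4aR,8aS)-4-[(tert-butyldimethylsilyl)oxy]-1-ethenyl-2,5,5,8a-tetramethyl-1,4,4a,5,6,7,8,8a-octahydronaphthalene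
Conditions: Ph3PCH3Br, KN(SiMe3)2, THF, −78 → 0 °C
Reagents that add atoms: methyltriphenylphosphonium bromide, C[P+](c1ccccc1)(c1ccccc1)c1ccccc1.[Br-]
Why: Wittig methylenation of an aldehyde at low temperature is faster than its enolisation, as known for α-cyclocitral-type β,γ-unsaturated aldehydes, so the C11=C12 vinyl group should form with C9 intact.

Step 11
Reactants: 15 methyl 4-hydroxybut-2-ynoate
Product: 16 methyl (2Z)-4-hydroxy-3-iodobut-2-enoate
Conditions: NaI, AcOH, 70 °C
Reagents that add atoms: sodium iodide, [Na+].[I-]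
Why: Hydroiodination of an ynoate with iodide in acetic acid is a kinetic anti conjugate addition of HI that places iodine cis to the ester and the CH2OH trans to it, a geometry from which no butenolide can form.

Step 12
Reactants: 14 vinyl compound; 16 (Z)-iodoenoate
Product: 18 methyl (2E)-5-[(1R,4R,4aR,8aS)-4-[(tert-butyldimethylsilyl)oxy]-2,5,5,8a-tetramethyl-1,4,4a,5,6,7,8,8a-octahydronaphthalen-1-yl]-3-(hydroxymethyl)pent-2-enoate, via homologous B-alkyl-9-BBN adduct 17 (not isolated)
Conditions: 9-BBN, THF, rt; then 16, PdCl2(dppf) (10 mol %), AsPh3, Cs2CO3, DMF/H2O, rt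
Reagents that add atoms: 9-borabicyclo[3.3.1]nonane, B1C2CCCC1CCC2 (its boron is carried by 17 only)
Why: Anti-Markovnikov hydroboration of the monosubstituted alkene followed by B-alkyl Suzuki–Miyaura coupling, in which oxidative addition of zerovalent palladium to the C–I bond and reductive elimination retain the alkene geometry, forms C12–C13 with the chain cis to the ester as the target requires.

Step 13
Reactants: 18 allylic alcohol
Product: 19 methyl (2E)-3-(acetoxymethyl)-5-[(1R,4R,4aR,8aS)-4-[(tert-butyldimethylsilyl)oxy]-2,5,5,8a-tetramethyl-1,4,4a,5,6,7,8,8a-octahydronaphthalen-1-yl]pent-2-enoate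
Conditions: Ac2O, pyridine, DMAP (cat.), CH2Cl2, 0 °C → rt
Reagents that add atoms: acetic anhydride, CC(=O)OC(C)=O
Why: DMAP-catalysed acylation of the only free hydroxyl, a primary allylic one, installs the C16 acetate.

Step 14
Reactants: 19 acetate
Product: 21 methyl (2E)-3-(acetoxymethyl)-5-[(1S,4R,4aR,8aS)-4-[(tert-butyldimethylsilyl)oxy]-2-formyl-5,5,8a-trimethyl-1,4,4a,5,6,7,8,8a-octahydronaphthalen-1-yl]pent-2-enoate, via C17 allylic alcohol 20 (not isolated)
Conditions: SeO2, 1,4-dioxane, 80 °C
Reagents that add atoms: selenium dioxide, O=[Se]=O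
Why: Riley oxidation should engage the electron-rich trisubstituted C7=C8 bond (the enoate alkene is deactivated) by an ene reaction at C7 and a [2,3]-sigmatropic shift that oxidises the C17 methyl in preference to the tertiary, hindered C9–H, as in the oxidation of drim-7-ene esters, and then carry the allylic alcohol on to the enal.

Step 15
Reactants: 21 silyl-protected enal
Product: 22 methyl (2E)-3-(acetoxymethyl)-5-[(1S,4R,4aR,8aS)-2-formyl-4-hydroxy-5,5,8a-trimethyl-1,4,4a,5,6,7,8,8a-octahydronaphthalen-1-yl]pent-2-enoate (CNP0112124.1)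
Conditions: HF·pyridine, pyridine, THF, 0 °C → rt
Reagents that add atoms: none
Why: Fluoride-mediated desilylation under buffered conditions should free the C6 hydroxyl without cleaving the acetate or methyl ester or dehydrating the γ-hydroxy enal.

Compound list
1 | 2,6-dimethyl-1,4-benzoquinone | CC1=CC(=O)C=C(C)C1=O | starting material
2 | 4-methylpenta-1,3-diene | C=CC=C(C)C | starting material
3 | (4aS,8aR)-2,5,5,8a-tetramethyl-4a,5,8,8a-tetrahydronaphthalene-1,4-dione | O=C1C(C)=CC(=O)[C@H]2C(C)(C)C=CC[C@@]12C | intermediate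
4 | (4aR,8aR)-2,5,5,8a-tetramethyl-4a,5,8,8a-tetrahydronaphthalene-1,4-dione | O=C1C(C)=CC(=O)[C@@H]2C(C)(C)C=CC[C@@]12C | intermediate
5 | (4S,4aR,8aR)-4-hydroxy-2,5,5,8a-tetramethyl-4a,5,8,8a-tetrahydronaphthalen-1(4H)-one | O=C1C(C)=C[C@H](O)[C@@H]2C(C)(C)C=CC[C@@]12C | intermediate
6 | (4R,4aR,8aR)-2,5,5,8a-tetramethyl-1-oxo-1,4,4a,5,8,8a-hexahydronaphthalen-4-yl 4-nitrobenzoate | O=C1C(C)=C[C@@H](OC(=O)c3ccc(cc3)[N+](=O)[O-])[C@@H]2C(C)(C)C=CC[C@@]12C | intermediate (not isolated)
7 | (4R,4aR,8aR)-4-hydroxy-2,5,5,8a-tetramethyl-4a,5,8,8a-tetrahydronaphthalen-1(4H)-one | O=C1C(C)=C[C@@H](O)[C@@H]2C(C)(C)C=CC[C@@]12C | intermediate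
8 | (4R,4aR,8aR)-4-[(tert-butyldimethylsilyl)oxy]-2,5,5,8a-tetramethyl-4a,5,8,8a-tetrahydronaphthalen-1(4H)-one | O=C1C(C)=C[C@@H](O[Si](C)(C)C(C)(C)C)[C@@H]2C(C)(C)C=CC[C@@]12C | intermediate
9 | (4R,4aR,8aR)-4-[(tert-butyldimethylsilyl)oxy]-2,5,5,8a-tetramethyl-4a,5,6,7,8,8a-hexahydronaphthalen-1(4H)-one | O=C1C(C)=C[C@@H](O[Si](C)(C)C(C)(C)C)[C@@H]2C(C)(C)CCC[C@@]12C | intermediate
10 | (4R,4aR,8aR)-4-[(tert-butyldimethylsilyl)oxy]-2,5,5,8a-tetramethyl-1-methylidene-1,4,4a,5,6,7,8,8a-octahydronaphthalene | C=C1C(C)=C[C@@H](O[Si](C)(C)C(C)(C)C)[C@@H]2C(C)(C)CCC[C@@]12C | intermediate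
11 | 9-{[(1R,4R,4aR,8aS)-4-[(tert-butyldimethylsilyl)oxy]-2,5,5,8a-tetramethyl-1,4,4a,5,6,7,8,8a-octahydronaphthalen-1-yl]methyl}-9-borabicyclo[3.3.1]nonane | B1(C2CCCC1CCC2)C[C@@H]3C(C)=C[C@@H](O[Si](C)(C)C(C)(C)C)[C@@H]4C(C)(C)CCC[C@@]34C | intermediate (not isolated)
12 | [(1R,4R,4aR,8aS)-4-[(tert-butyldimethylsilyl)oxy]-2,5,5,8a-tetramethyl-1,4,4a,5,6,7,8,8a-octahydronaphthalen-1-yl]methanol | OC[C@@H]1C(C)=C[C@@H](O[Si](C)(C)C(C)(C)C)[C@@H]2C(C)(C)CCC[C@@]12C | intermediate
13 | (1R,4R,4aR,8aR)-4-[(tert-butyldimethylsilyl)oxy]-2,5,5,8a-tetramethyl-1,4,4a,5,6,7,8,8a-octahydronaphthalene-1-carbaldehyde | O=C[C@@H]1C(C)=C[C@@H](O[Si](C)(C)C(C)(C)C)[C@@H]2C(C)(C)CCC[C@@]12C | intermediate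
14 | (1R,4R,4aR,8aS)-4-[(tert-butyldimethylsilyl)oxy]-1-ethenyl-2,5,5,8a-tetramethyl-1,4,4a,5,6,7,8,8a-octahydronaphthalene | C=C[C@@H]1C(C)=C[C@@H](O[Si](C)(C)C(C)(C)C)[C@@H]2C(C)(C)CCC[C@@]12C | intermediate
15 | methyl 4-hydroxybut-2-ynoate | COC(=O)C#CCO | starting material
16 | methyl (2Z)-4-hydroxy-3-iodobut-2-enoate | COC(=O)/C=C(\I)CO | intermediate
17 | 9-{2-[(1R,4R,4aR,8aS)-4-[(tert-butyldimethylsilyl)oxy]-2,5,5,8a-tetramethyl-1,4,4a,5,6,7,8,8a-octahydronaphthalen-1-yl]ethyl}-9-borabicyclo[3.3.1]nonane | B1(C2CCCC1CCC2)CC[C@@H]3C(C)=C[C@@H](O[Si](C)(C)C(C)(C)C)[C@@H]4C(C)(C)CCC[C@@]34C | intermediate (not isolated)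
18 | methyl (2E)-5-[(1R,4R,4aR,8aS)-4-[(tert-butyldimethylsilyl)oxy]-2,5,5,8a-tetramethyl-1,4,4a,5,6,7,8,8a-octahydronaphthalen-1-yl]-3-(hydroxymethyl)pent-2-enoate | COC(=O)/C=C(\CC[C@@H]1C(C)=C[C@@H](O[Si](C)(C)C(C)(C)C)[C@@H]2C(C)(C)CCC[C@@]12C)CO | intermediate
19 | methyl (2E)-3-(acetoxymethyl)-5-[(1R,4R,4aR,8aS)-4-[(tert-butyldimethylsilyl)oxy]-2,5,5,8a-tetramethyl-1,4,4a,5,6,7,8,8a-octahydronaphthalen-1-yl]pent-2-enoate | COC(=O)/C=C(\CC[C@@H]1C(C)=C[C@@H](O[Si](C)(C)C(C)(C)C)[C@@H]2C(C)(C)CCC[C@@]12C)COC(C)=O | intermediate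
20 | methyl (2E)-3-(acetoxymethyl)-5-[(1S,4R,4aR,8aS)-4-[(tert-butyldimethylsilyl)oxy]-2-(hydroxymethyl)-5,5,8a-trimethyl-1,4,4a,5,6,7,8,8a-octahydronaphthalen-1-yl]pent-2-enoate | COC(=O)/C=C(\CC[C@@H]1C(CO)=C[C@@H](O[Si](C)(C)C(C)(C)C)[C@@H]2C(C)(C)CCC[C@@]12C)COC(C)=O | intermediate (not isolated)
21 | methyl (2E)-3-(acetoxymethyl)-5-[(1S,4R,4aR,8aS)-4-[(tert-butyldimethylsilyl)oxy]-2-formyl-5,5,8a-trimethyl-1,4,4a,5,6,7,8,8a-octahydronaphthalen-1-yl]pent-2-enoate | COC(=O)/C=C(\CC[C@@H]1C(C=O)=C[C@@H](O[Si](C)(C)C(C)(C)C)[C@@H]2C(C)(C)CCC[C@@]12C)COC(C)=O | intermediate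
22 | methyl (2E)-3-(acetoxymethyl)-5-[(1S,4R,4aR,8aS)-2-formyl-4-hydroxy-5,5,8a-trimethyl-1,4,4a,5,6,7,8,8a-octahydronaphthalen-1-yl]pent-2-enoate (CNP0112124.1) | COC(=O)/C=C(\CC[C@@H]1C(C=O)=C[C@@H](O)[C@@H]2C(C)(C)CCC[C@@]12C)COC(C)=O | target

Total step count: 15. Longest linear sequence: 14 (steps 1–10 and 12–15; step 11 prepares the coupling partner).

Steps most likely to fail

Step 1. The cis-methyl of the CMe2 terminus disfavours the s-cis conformer of the diene, so turnover of the chiral acid may be slow, and acid-induced oligomerisation of the diene or erosion of facial discrimination may compete. Fallback: starting from 1 and 2, the cycloaddition is promoted by an achiral Lewis acid (BF3·OEt2, CH2Cl2, −78 °C), which should bind the same carbonyl and give the same regiochemistry as the racemic cis adduct F1. The conditions of steps 2 and 3 then give the racemic trans ene-dione F2 and the racemic axial alcohol F3. The Mitsunobu inversion is run with (S)-2-methoxy-2-phenylacetic acid in place of 4-nitrobenzoic acid, so that inversion and resolution coincide: it should give the desired diastereomeric O-methylmandelate F4 and the undesired diastereomeric O-methylmandelate F5, to be separated by chromatography or crystallisation. Methanolysis of F4 (K2CO3, MeOH) rejoins the route at 7.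

Step 2. The base equilibration may stop at a cis/trans mixture if the two ring-fusion epimers are close in energy. Fallback: starting from 3, soft enolisation (TMSOTf, Et3N, CH2Cl2, 0 °C) gives the trimethylsilyl dienol ether F6, in which C5 is trigonal. Protodesilylation at low temperature (Bu4NF, AcOH, THF, −78 °C) then places the proton on C5 under kinetic control, from the face opposite the angular C20 methyl, and rejoins the route at 4 without relying on the position of the equilibrium.

Step 4. Activation of the axial C6 hydroxyl, which sits beside the syn-axial C20 and C4 methyl groups, may be slow, and anti elimination of the activated oxygen with the trans-diaxial H5 to a conjugated dienone may outrun substitution. Fallback: starting from 5, a Meerwein–Ponndorf–Verley/Oppenauer redox equilibration (Al(OiPr)3, catalytic acetone, toluene, 80 °C) shuttles hydride reversibly between the aluminium alkoxide and the C6 ketone 4. It should converge on the more stable equatorial epimer and so rejoin the route at 7. This replaces SN2 inversion by thermodynamic control and makes no new compound.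

Further compounds
F1 | step 1 | rac-(4aS,8aR)-2,5,5,8a-tetramethyl-4a,5,8,8a-tetrahydronaphthalene-1,4-dione (racemic cis adduct) | O=C1C(C)=CC(=O)[C@H]2C(C)(C)C=CC[C@@]12C.O=C1C(C)=CC(=O)[C@@H]2C(C)(C)C=CC[C@]12C
F2 | step 1 | rac-(4aR,8aR)-2,5,5,8a-tetramethyl-4a,5,8,8a-tetrahydronaphthalene-1,4-dione (racemic trans ene-dione) | O=C1C(C)=CC(=O)[C@@H]2C(C)(C)C=CC[C@@]12C.O=C1C(C)=CC(=O)[C@H]2C(C)(C)C=CC[C@]12C
F3 | step 1 | rac-(4S,4aR,8aR)-4-hydroxy-2,5,5,8a-tetramethyl-4a,5,8,8a-tetrahydronaphthalen-1(4H)-one (racemic axial alcohol) | O=C1C(C)=C[C@H](O)[C@@H]2C(C)(C)C=CC[C@@]12C.O=C1C(C)=C[C@@H](O)[C@H]2C(C)(C)C=CC[C@]12C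
F4 | step 1 | (4R,4aR,8aR)-2,5,5,8a-tetramethyl-1-oxo-1,4,4a,5,8,8a-hexahydronaphthalen-4-yl (2S)-2-methoxy-2-phenylacetate | O=C1C(C)=C[C@@H](OC(=O)[C@@H](OC)c3ccccc3)[C@@H]2C(C)(C)C=CC[C@@]12C
F5 | step 1 | (4S,4aS,8aS)-2,5,5,8a-tetramethyl-1-oxo-1,4,4a,5,8,8a-hexahydronaphthalen-4-yl (2S)-2-methoxy-2-phenylacetate | O=C1C(C)=C[C@H](OC(=O)[C@@H](OC)c3ccccc3)[C@H]2C(C)(C)C=CC[C@]12C
F6 | step 2 | (8aR)-2,5,5,8a-tetramethyl-4-[(trimethylsilyl)oxy]-5,8-dihydronaphthalen-1(8aH)-one | O=C1C(C)=CC(O[Si](C)(C)C)=C2C(C)(C)C=CC[C@@]12C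
F0 | step 4 | none | none
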